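## Retrosynthetic overview

- Numbering: dihydrobenzofuran O1, C2 (syringyl ring), C3 (C9H2–O arm), ring A = benzene ring C3a–C7a (C5 propenyl chain, C7 OMe), ring B = O1–C2–C3–C3a–C7a. The two 4-hydroxybenzoates are cut back to a diol, the propenol chain to a C5 formyl group, and the C9 hydroxyl to a C9–O–N alkoxyamine.
- Feature on which the strategy rests: C3 is bonded to C3a, the ring A carbon ortho to O1, and carries the oxygenated one-carbon arm C9. This is the pattern left by a 5-exo aryl radical closure of an ortho-iodoaryl 1-arylallyl ether whose new primary radical takes up oxygen.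
- Key disconnection: C3–C3a and C9–O, back to an (S)-configured aryl iodide allyl ether and a nitroxide; C3 is set from C2.
- C2 and the C2–O1 bond come from an iridium-catalysed branched-selective allylic etherification of 5-iodovanillin with a silyl-protected sinapyl carbonate made from syringaldehyde.
- Ring order: the syringyl ring and ring A are bought; ring B is the only ring formed, in the key step.

Key step: step 6

Assumption: the (Sa,Sc,Sc) antipode of the phosphoramidite is written in step 5 as the one expected to give the (S)-ether; should the sense of induction prove opposite, the (Ra,Rc,Rc) ligand is used and nothing else changes.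

## Route

Step 1
Reactants: 1 syringaldehyde (4-hydroxy-3,5-dimethoxybenzaldehyde)
Product: 2 3,5-dimethoxy-4-(triisopropylsilyloxy)benzaldehyde
Conditions: i-Pr3SiCl, imidazole, DMF, rt
Reagents that add atoms: triisopropylsilyl chloride, CC(C)[Si](Cl)(C(C)C)C(C)C
Why: Silyl ether formation at the phenol; the bulky aryl triisopropylsilyl ether is expected to survive the phosphonate anions, phenoxide, hydride, tin radical and warm acetic acid steps ahead and to leave with fluoride at the end.

Step 2
Reactants: 2 3,5-dimethoxy-4-(triisopropylsilyloxy)benzaldehyde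
Product: 3 ethyl (E)-3-[3,5-dimethoxy-4-(triisopropylsilyloxy)phenyl]prop-2-enoate
Conditions: (EtO)2P(O)CH2CO2Et, NaH, THF, 0 °C to rt
Reagents that add atoms: triethyl phosphonoacetate, CCOC(=O)CP(=O)(OCC)OCC
Why: Horner–Wadsworth–Emmons olefination with a stabilised phosphonate anion should give the (E)-enoate.

Step 3
Reactants: 3 ethyl (E)-3-[3,5-dimethoxy-4-(triisopropylsilyloxy)phenyl]prop-2-enoate
Product: 4 (E)-3-[3,5-dimethoxy-4-(triisopropylsilyloxy)phenyl]prop-2-en-1-ol
Conditions: i-Bu2AlH (2.3 equiv), CH2Cl2, −78 °C; aq. potassium sodium tartrate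
Reagents that add atoms: none
Why: 1,2-Reduction of the conjugated ester with diisobutylaluminium hydride at low temperature gives the allylic alcohol and leaves the aryl silyl ether and the alkene geometry untouched.

Step 4
Reactants: 4 (E)-3-[3,5-dimethoxy-4-(triisopropylsilyloxy)phenyl]prop-2-en-1-ol
Product: 5 (E)-3-[3,5-dimethoxy-4-(triisopropylsilyloxy)phenyl]prop-2-enyl methyl carbonate
Conditions: ClCO2Me, pyridine, CH2Cl2, 0 °C
Reagents that add atoms: methyl chloroformate, COC(=O)Cl
Why: O-Acylation of the primary allylic alcohol (carbonate formation) installs the leaving group for the iridium-catalysed substitution.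

Step 5
Reactants: 5 (E)-3-[3,5-dimethoxy-4-(triisopropylsilyloxy)phenyl]prop-2-enyl methyl carbonate; 6 5-iodovanillin (4-hydroxy-3-iodo-5-methoxybenzaldehyde)
Product: 8 (S)-4-{1-[3,5-dimethoxy-4-(triisopropylsilyloxy)phenyl]prop-2-enyloxy}-3-iodo-5-methoxybenzaldehyde, via sodium 4-formyl-2-iodo-6-methoxyphenolate 7 (not isolated)
Conditions: 6 (1.5 equiv), NaH, THF, 0 °C; then 5, [Ir(cod)Cl]2 (2 mol%), (Sa,Sc,Sc)-O,O'-(1,1'-binaphthyl-2,2'-diyl)-N,N-bis(1-phenylethyl)phosphoramidite (4 mol%; pre-activated with n-PrNH2, volatiles removed), THF, rt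
Reagents that add atoms: none
Why: Iridium-catalysed asymmetric allylic etherification: the cyclometalated monovalent iridium–phosphoramidite catalyst ionises the carbonate to an allyl complex that the phenoxide attacks at the aryl-bearing terminus, which gives the branched ether and sets C2 as S under ligand control, with the aldehyde, aryl iodide and silyl ether expected to be inert at room temperature.

Step 6
Reactants: 8 (S)-4-{1-[3,5-dimethoxy-4-(triisopropylsilyloxy)phenyl]prop-2-enyloxy}-3-iodo-5-methoxybenzaldehyde; 9 TEMPO (2,2,6,6-tetramethylpiperidin-1-oxyl)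
Product: 12 (2S,3R)-2-[3,5-dimethoxy-4-(triisopropylsilyloxy)phenyl]-7-methoxy-3-[(2,2,6,6-tetramethylpiperidin-1-yloxy)methyl]-2,3-dihydrobenzofuran-5-carbaldehyde, via C3a aryl radical 10 (not isolated), via cyclised C9 alkyl radical 11 (not isolated)
Conditions: Bu3SnH (4 equiv, in portions), TEMPO (6 equiv, in portions), degassed PhH (0.05 M), 70 °C
Reagents that add atoms: none
Why: Hydrogen transfer from Bu3SnH to TEMPO gives the tributylstannyl radical, which abstracts iodine from 8 to give the σ-aryl radical 10 at C3a; 10 adds to the internal vinyl carbon in a 5-exo-trig closure that forms the C3–C3a bond and ring B, and the primary C9 radical 11 then couples with TEMPO to form the C9–O bond of 12. The closest known reaction type is the tin hydride-mediated 5-exo aryl radical–alkene cyclisation with in situ nitroxide capture of the cyclised radical. C2 is carried in unchanged from 8, and C3 is set under substrate control: in the chair-like transition state the C2 aryl group sits pseudo-equatorial and the vinyl terminus C9 turns away from it, so C9 should end up trans to the aryl group, which is (2S,3R). The step needs 5-exo closure to outrun 1,5-hydrogen transfer from the doubly activated C2–H, which the very fast cyclisation of ortho-allyloxyaryl radicals should secure, and it needs TEMPO capture of 11 to outrun reduction by tin hydride, which the excess of nitroxide and the portionwise addition of Bu3SnH should secure. Iodine abstraction should outrun attack of tin on the aldehyde because of the weak aryl C–I bond, and any cis isomer should be separable by chromatography at this stage.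

Step 7
Reactants: 12 (2S,3R)-2-[3,5-dimethoxy-4-(triisopropylsilyloxy)phenyl]-7-methoxy-3-[(2,2,6,6-tetramethylpiperidin-1-yloxy)methyl]-2,3-dihydrobenzofuran-5-carbaldehyde
Product: 13 ethyl (E)-3-{(2S,3R)-2-[3,5-dimethoxy-4-(triisopropylsilyloxy)phenyl]-7-methoxy-3-[(2,2,6,6-tetramethylpiperidin-1-yloxy)methyl]-2,3-dihydrobenzofuran-5-yl}prop-2-enoate
Conditions: (EtO)2P(O)CH2CO2Et, NaH, THF, 0 °C to rt
Reagents that add atoms: triethyl phosphonoacetate, CCOC(=O)CP(=O)(OCC)OCC
Why: Horner–Wadsworth–Emmons olefination of the aromatic aldehyde should give the (E)-enoate, the alkoxyamine, the silyl ether and the non-acidic C2 and C3 centres being untouched.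

Step 8
Reactants: 13 ethyl (E)-3-{(2S,3R)-2-[3,5-dimethoxy-4-(triisopropylsilyloxy)phenyl]-7-methoxy-3-[(2,2,6,6-tetramethylpiperidin-1-yloxy)methyl]-2,3-dihydrobenzofuran-5-yl}prop-2-enoate
Product: 14 ethyl (E)-3-{(2S,3R)-2-[3,5-dimethoxy-4-(triisopropylsilyloxy)phenyl]-3-(hydroxymethyl)-7-methoxy-2,3-dihydrobenzofuran-5-yl}prop-2-enoate
Conditions: Zn dust, AcOH/THF/H2O (3:1:1), 55 °C
Reagents that add atoms: none
Why: Dissolving-metal reductive cleavage of the alkoxyamine N–O bond frees the C9 alcohol; it is placed before the ester reduction because the conjugated ester and the aryl silyl ether should tolerate warm acetic acid, whereas the electron-rich cinnamyl alcohol made in step 9 would be prone to acid-induced ionisation.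

Step 9
Reactants: 14 ethyl (E)-3-{(2S,3R)-2-[3,5-dimethoxy-4-(triisopropylsilyloxy)phenyl]-3-(hydroxymethyl)-7-methoxy-2,3-dihydrobenzofuran-5-yl}prop-2-enoate
Product: 15 (E)-3-{(2S,3R)-2-[3,5-dimethoxy-4-(triisopropylsilyloxy)phenyl]-3-(hydroxymethyl)-7-methoxy-2,3-dihydrobenzofuran-5-yl}prop-2-en-1-ol
Conditions: i-Bu2AlH (3.5 equiv), CH2Cl2, −78 °C; aq. potassium sodium tartrate
Reagents that add atoms: none
Why: 1,2-Reduction of the conjugated ester with diisobutylaluminium hydride gives the (E)-allylic alcohol, the free C9 hydroxyl only consuming one further equivalent of hydride as its aluminium alkoxide.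

Step 10
Reactants: 16 4-hydroxybenzoic acid
Product: 18 4-(tert-butyldimethylsilyloxy)benzoic acid, via tert-butyldimethylsilyl 4-(tert-butyldimethylsilyloxy)benzoate 17 (not isolated)
Conditions: t-BuMe2SiCl (2.5 equiv), imidazole, DMF, rt; then AcOH/THF/H2O (3:1:1), rt
Reagents that add atoms: tert-butyldimethylsilyl chloride, CC(C)(C)[Si](C)(C)Cl
Why: Silylation of both the phenol and the acid followed by selective hydrolysis of the much more labile silyl ester masks the phenol, so that only the carboxyl group acylates in step 11.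

Step 11
Reactants: 15 (E)-3-{(2S,3R)-2-[3,5-dimethoxy-4-(triisopropylsilyloxy)phenyl]-3-(hydroxymethyl)-7-methoxy-2,3-dihydrobenzofuran-5-yl}prop-2-en-1-ol; 18 4-(tert-butyldimethylsilyloxy)benzoic acid (2.4 equiv)
Product: 19 (E)-3-{(2S,3R)-3-{[4-(tert-butyldimethylsilyloxy)benzoyloxy]methyl}-2-[3,5-dimethoxy-4-(triisopropylsilyloxy)phenyl]-7-methoxy-2,3-dihydrobenzofuran-5-yl}prop-2-enyl 4-(tert-butyldimethylsilyloxy)benzoate
Conditions: DCC, DMAP (cat.), CH2Cl2, 0 °C to rt
Reagents that add atoms: none
Why: Steglich esterification (carbodiimide activation with DMAP acyl transfer) of both primary hydroxyls under neutral conditions should leave the silyl ethers, ring B and both stereocentres intact.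

Step 12
Reactants: 19 (E)-3-{(2S,3R)-3-{[4-(tert-butyldimethylsilyloxy)benzoyloxy]methyl}-2-[3,5-dimethoxy-4-(triisopropylsilyloxy)phenyl]-7-methoxy-2,3-dihydrobenzofuran-5-yl}prop-2-enyl 4-(tert-butyldimethylsilyloxy)benzoate
Product: 20 quiquesetinerviusin B
Conditions: Bu4NF/AcOH (1:1, 4 equiv), THF, 0 °C to rt
Reagents that add atoms: none
Why: Fluoride-mediated desilylation of the three aryl silyl ethers; acetic acid buffering keeps the liberated phenols protonated, so the benzoate esters should not be cleaved or transferred and the para-hydroxybenzylic C2–O1 bond should not open through a quinone methide.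

## Compound list

1 | syringaldehyde (4-hydroxy-3,5-dimethoxybenzaldehyde) | COc1cc(C=O)cc(OC)c1O | starting material
2 | 3,5-dimethoxy-4-(triisopropylsilyloxy)benzaldehyde | COc1cc(C=O)cc(OC)c1O[Si](C(C)C)(C(C)C)C(C)C | intermediate
3 | ethyl (E)-3-[3,5-dimethoxy-4-(triisopropylsilyloxy)phenyl]prop-2-enoate | CCOC(=O)/C=C/c1cc(OC)c(O[Si](C(C)C)(C(C)C)C(C)C)c(OC)c1 | intermediate
4 | (E)-3-[3,5-dimethoxy-4-(triisopropylsilyloxy)phenyl]prop-2-en-1-ol | OC/C=C/c1cc(OC)c(O[Si](C(C)C)(C(C)C)C(C)C)c(OC)c1 | intermediate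
5 | (E)-3-[3,5-dimethoxy-4-(triisopropylsilyloxy)phenyl]prop-2-enyl methyl carbonate | COC(=O)OC/C=C/c1cc(OC)c(O[Si](C(C)C)(C(C)C)C(C)C)c(OC)c1 | intermediate
6 | 5-iodovanillin (4-hydroxy-3-iodo-5-methoxybenzaldehyde) | COc1cc(C=O)cc(I)c1O | starting material
7 | sodium 4-formyl-2-iodo-6-methoxyphenolate | COc1cc(C=O)cc(I)c1[O-].[Na+] | intermediate
8 | (S)-4-{1-[3,5-dimethoxy-4-(triisopropylsilyloxy)phenyl]prop-2-enyloxy}-3-iodo-5-methoxybenzaldehyde | COc1cc([C@H](C=C)Oc2c(I)cc(C=O)cc2OC)cc(OC)c1O[Si](C(C)C)(C(C)C)C(C)C | intermediate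
9 | TEMPO (2,2,6,6-tetramethylpiperidin-1-oxyl) | CC1(C)CCCC(C)(C)N1[O] | starting material
10 | (S)-2-{1-[3,5-dimethoxy-4-(triisopropylsilyloxy)phenyl]prop-2-enyloxy}-5-formyl-3-methoxyphenyl radical (C3a aryl radical) | COc1cc([C@H](C=C)Oc2[c]cc(C=O)cc2OC)cc(OC)c1O[Si](C(C)C)(C(C)C)C(C)C | intermediate
11 | 2,3-trans-{2-[3,5-dimethoxy-4-(triisopropylsilyloxy)phenyl]-5-formyl-7-methoxy-2,3-dihydrobenzofuran-3-yl}methyl radical (formally 2S,3S, because C9 carries no oxygen yet; same spatial arrangement as 12) | COc1cc([C@H]2Oc3c(OC)cc(C=O)cc3[C@@H]2[CH2])cc(OC)c1O[Si](C(C)C)(C(C)C)C(C)C | intermediate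
12 | (2S,3R)-2-[3,5-dimethoxy-4-(triisopropylsilyloxy)phenyl]-7-methoxy-3-[(2,2,6,6-tetramethylpiperidin-1-yloxy)methyl]-2,3-dihydrobenzofuran-5-carbaldehyde | COc1cc([C@H]2Oc3c(OC)cc(C=O)cc3[C@@H]2CON2C(C)(C)CCCC2(C)C)cc(OC)c1O[Si](C(C)C)(C(C)C)C(C)C | intermediate
13 | ethyl (E)-3-{(2S,3R)-2-[3,5-dimethoxy-4-(triisopropylsilyloxy)phenyl]-7-methoxy-3-[(2,2,6,6-tetramethylpiperidin-1-yloxy)methyl]-2,3-dihydrobenzofuran-5-yl}prop-2-enoate | COc1cc([C@H]2Oc3c(OC)cc(/C=C/C(=O)OCC)cc3[C@@H]2CON2C(C)(C)CCCC2(C)C)cc(OC)c1O[Si](C(C)C)(C(C)C)C(C)C | intermediate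
14 | ethyl (E)-3-{(2S,3R)-2-[3,5-dimethoxy-4-(triisopropylsilyloxy)phenyl]-3-(hydroxymethyl)-7-methoxy-2,3-dihydrobenzofuran-5-yl}prop-2-enoate | COc1cc([C@H]2Oc3c(OC)cc(/C=C/C(=O)OCC)cc3[C@@H]2CO)cc(OC)c1O[Si](C(C)C)(C(C)C)C(C)C | intermediate
15 | (E)-3-{(2S,3R)-2-[3,5-dimethoxy-4-(triisopropylsilyloxy)phenyl]-3-(hydroxymethyl)-7-methoxy-2,3-dihydrobenzofuran-5-yl}prop-2-en-1-ol | COc1cc([C@H]2Oc3c(OC)cc(/C=C/CO)cc3[C@@H]2CO)cc(OC)c1O[Si](C(C)C)(C(C)C)C(C)C | intermediate
16 | 4-hydroxybenzoic acid | O=C(O)c1ccc(O)cc1 | starting material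
17 | tert-butyldimethylsilyl 4-(tert-butyldimethylsilyloxy)benzoate | CC(C)(C)[Si](C)(C)OC(=O)c1ccc(O[Si](C)(C)C(C)(C)C)cc1 | intermediate
18 | 4-(tert-butyldimethylsilyloxy)benzoic acid | CC(C)(C)[Si](C)(C)Oc1ccc(C(=O)O)cc1 | intermediate
19 | (E)-3-{(2S,3R)-3-{[4-(tert-butyldimethylsilyloxy)benzoyloxy]methyl}-2-[3,5-dimethoxy-4-(triisopropylsilyloxy)phenyl]-7-methoxy-2,3-dihydrobenzofuran-5-yl}prop-2-enyl 4-(tert-butyldimethylsilyloxy)benzoate | COc1cc([C@H]2Oc3c(OC)cc(/C=C/COC(=O)c4ccc(O[Si](C)(C)C(C)(C)C)cc4)cc3[C@@H]2COC(=O)c2ccc(O[Si](C)(C)C(C)(C)C)cc2)cc(OC)c1O[Si](C(C)C)(C(C)C)C(C)C | intermediate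
20 | quiquesetinerviusin B, (2S,3R) | COc1cc([C@H]2Oc3c(OC)cc(/C=C/COC(=O)c4ccc(O)cc4)cc3[C@@H]2COC(=O)c2ccc(O)cc2)cc(OC)c1O | target

## Step count

Total: 12 steps. Longest linear sequence: 11 steps (steps 1–9, 11 and 12); step 10 is a one-step side branch.

## Steps most likely to fail

**Step 6 (radical cyclisation with nitroxide capture).** The tin hydride and the nitroxide may consume each other faster than the iodide is turned over. The C9 radical may be reduced before it is captured. The aldehyde may be attacked during the long exposure to excess tin hydride. The fallback sets out from 8 and returns at 14. Horner–Wadsworth–Emmons olefination of 8 (triethyl phosphonoacetate, NaH, THF) comes first and gives ethyl (E)-3-{4-[(S)-1-(3,5-dimethoxy-4-triisopropylsilyloxyphenyl)prop-2-enyloxy]-3-iodo-5-methoxyphenyl}prop-2-enoate F1, so that no aldehyde enters the radical step. F1 is then cyclised under aerobic tin hydride conditions (Bu3SnH added slowly, dry air, toluene, 0 °C to rt), a known oxygenative radical cyclisation. The same aryl radical closes 5-exo and the C9 radical is captured by dioxygen, giving the 2,3-trans hydroperoxide ethyl (E)-3-{(2S,3R)-2-[3,5-dimethoxy-4-(triisopropylsilyloxy)phenyl]-3-(hydroperoxymethyl)-7-methoxy-2,3-dihydrobenzofuran-5-yl}prop-2-enoate F2. F2 is reduced in the same flask with PPh3 to hydroxy ester 14. No nitroxide is used and no N–O bond has to be cleaved.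

**Step 5 (iridium-catalysed etherification).** The phenoxide is flanked by iodine and methoxy and is weakly nucleophilic, so attack on the allyl complex may be slow and let the linear ether or methoxide capture compete. The product carries a good aryloxide leaving group, so the catalyst may re-ionise it and erode regio- and enantiopurity. The fallback sets out from 5 and returns at 8; it sets C2 with a small nucleophile and then forms the ether stereospecifically. Iridium-catalysed allylic hydroxylation of 5 ([Ir(cod)Cl]2, the same phosphoramidite, KHCO3 as oxygen nucleophile) should give (S)-1-[3,5-dimethoxy-4-(triisopropylsilyloxy)phenyl]prop-2-en-1-ol F3. Acylation with Boc2O and catalytic DMAP gives (S)-tert-butyl 1-[3,5-dimethoxy-4-(triisopropylsilyloxy)phenyl]prop-2-enyl carbonate F4. Ruthenium-catalysed allylic etherification of F4 with phenol 6 ([Cp*Ru(MeCN)3]PF6, rt) is branched-selective and stereospecific with net retention, and should give 8.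

**Step 12 (global desilylation).** The triisopropylsilyl ether between two methoxy groups may be cleaved only slowly under buffered fluoride. More basic conditions risk acyl transfer or loss of the 4-hydroxybenzoates, and phenoxide-triggered opening of ring B through a quinone methide. The fallback sets out from 15 and returns at 20. The silyl group is removed before the esters are made (Bu4NF/AcOH, THF), giving (E)-3-[(2S,3R)-2-(4-hydroxy-3,5-dimethoxyphenyl)-3-(hydroxymethyl)-7-methoxy-2,3-dihydrobenzofuran-5-yl]prop-2-en-1-ol F5. Both primary alcohols of F5 are then esterified with unprotected 4-hydroxybenzoic acid 16 by Mitsunobu reaction (PPh3, DIAD, THF, 0 °C). The carboxylic acid is by far the most acidic pronucleophile, so the phenols should stay free and 20 should form directly.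

## Further compounds

F1 | step 6 | ethyl (E)-3-{4-[(S)-1-(3,5-dimethoxy-4-triisopropylsilyloxyphenyl)prop-2-enyloxy]-3-iodo-5-methoxyphenyl}prop-2-enoate | COc1cc([C@H](C=C)Oc2c(I)cc(/C=C/C(=O)OCC)cc2OC)cc(OC)c1O[Si](C(C)C)(C(C)C)C(C)C
F2 | step 6 | ethyl (E)-3-{(2S,3R)-2-[3,5-dimethoxy-4-(triisopropylsilyloxy)phenyl]-3-(hydroperoxymethyl)-7-methoxy-2,3-dihydrobenzofuran-5-yl}prop-2-enoate | COc1cc([C@H]2Oc3c(OC)cc(/C=C/C(=O)OCC)cc3[C@@H]2COO)cc(OC)c1O[Si](C(C)C)(C(C)C)C(C)C
F3 | step 5 | (S)-1-[3,5-dimethoxy-4-(triisopropylsilyloxy)phenyl]prop-2-en-1-ol | COc1cc([C@H](C=C)O)cc(OC)c1O[Si](C(C)C)(C(C)C)C(C)C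
F4 | step 5 | (S)-tert-butyl 1-[3,5-dimethoxy-4-(triisopropylsilyloxy)phenyl]prop-2-enyl carbonate | COc1cc([C@H](C=C)OC(=O)OC(C)(C)C)cc(OC)c1O[Si](C(C)C)(C(C)C)C(C)C
F5 | step 12 | (E)-3-[(2S,3R)-2-(4-hydroxy-3,5-dimethoxyphenyl)-3-(hydroxymethyl)-7-methoxy-2,3-dihydrobenzofuran-5-yl]prop-2-en-1-ol | COc1cc([C@H]2Oc3c(OC)cc(/C=C/CO)cc3[C@@H]2CO)cc(OC)c1O
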